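Ring A is cut at C3–C4 and C5–C10. It carries oxygen at C3 flanked by mutually cis methyl groups on C4 and C5, and C10 must be functionalised for ring fusion. This pattern maps onto a trisubstituted E enal (both methyls, formyl carbon C6) and a butadiene oxygenated at both termini. One catalytic enantioselective Diels–Alder reaction closes ring A, makes both bonds and sets C3, C4 and C5. The diene is used as its electron-rich E,E bis(silyl ether), made in one step from the commercial but sluggish diacetate. C6 and a C10 ketone later take up pentane-2,4-dione to close ring B; the Z thioacrylate ester is attached last.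

Key step: step 2

Remark: atom labels follow the target skeleton (ring A = C1, C2, C3, C4, C5, C10; ring B = C5 to C10; C11 = carbinol carbon). The side-chain alkene is read as Z (MeS cis to the carbonyl), as the target SMILES encodes.
Remark: the oxazaborolidine of step 2 is prepared beforehand from (R)-α,α-diphenylprolinol and (2-methylphenyl)boronic acid (toluene, azeotropic removal of water) and is not counted as a step.

Step 1
Reactants: 1 (1E,3E)-buta-1,3-diene-1,4-diyl diacetate
Product: 3 (1E,3E)-1,4-bis[(tert-butyldimethylsilyl)oxy]buta-1,3-diene, via dilithium (1E,3E)-buta-1,3-diene-1,4-bis(olate) 2 (not isolated)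
Conditions: MeLi (4.1 equiv), THF, −78 °C (1 added to MeLi); then TBSCl (2.2 equiv), DMPU, −78 °C → rt
Reagents that add atoms: tert-butyldimethylsilyl chloride, CC(C)(C)[Si](C)(C)Cl
Why: Cleavage of each enol acetate by two equivalents of MeLi gives the lithium enolate with retention of the E geometry (the acetone released is trapped as tert-butoxide), and O-silylation of the bis-enolate should give the E,E bis(silyl dienol ether), a far more electron-rich diene than its diacetate parent.

Step 2
Reactants: 3 (1E,3E)-1,4-bis[(tert-butyldimethylsilyl)oxy]buta-1,3-diene; 4 (E)-2-methylbut-2-enal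
Product: 5 (1R,2S,5R,6R)-2,5-bis[(tert-butyldimethylsilyl)oxy]-1,6-dimethylcyclohex-3-ene-1-carbaldehyde
Conditions: (R)-3,3-diphenyl-1-(2-methylphenyl)tetrahydro-1H,3H-pyrrolo[1,2-c][1,3,2]oxazaborole (15 mol %), HNTf2 (12 mol %), 4 (2 equiv), CH2Cl2, −78 → −40 °C
Reagents that add atoms: none
Why: This is a normal-demand, concerted but asynchronous [4+2] cycloaddition of the boron-bound s-trans enal with the s-cis diene, the closest known type being the oxazaborolidinium-catalysed enantioselective Diels–Alder reaction of 2-substituted enals with oxygenated dienes. Ring A is closed by intermolecular cycloaddition, the C3–C4 and C5–C10 bonds forming suprafacially on both partners in one event. The cis methyls at C4 and C5 follow from the E geometry of 4, the cis oxygens at C3 and C10 from the E,E geometry of 3, and the placement of both oxygens cis to C6 from endo orientation of the activated formyl group. Absolute configuration comes from the catalyst, which holds the enal by B–O coordination and a formyl C–H···O contact and blocks one face with its aryl wall, so that the diene must add to the Cα-Si/Cβ-Re face; the (R) catalyst is expected to do this, and its antipode is equally available should the sense prove opposite. The step needs C=C over C=O chemoselectivity, endo selectivity and facial selectivity; the concerted path keeps silicon on oxygen, and because C10 is oxidised later only C3 depends on the endo mode.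

Step 3
Reactants: 5 (1R,2S,5R,6R)-2,5-bis[(tert-butyldimethylsilyl)oxy]-1,6-dimethylcyclohex-3-ene-1-carbaldehyde
Product: 6 (1R,2R,3R,6S)-3,6-bis[(tert-butyldimethylsilyl)oxy]-1,2-dimethylcyclohexane-1-carbaldehyde
Conditions: H2 (1 atm), Rh/Al2O3 (5 wt %), EtOAc, rt
Reagents that add atoms: none
Why: Heterogeneous hydrogenation of the cis-disubstituted ring alkene over rhodium, which has little tendency to cleave allylic C–O bonds or to reduce a hindered aliphatic aldehyde, should saturate C1–C2 without creating a stereocentre.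

Step 4
Reactants: 6 (1R,2R,3R,6S)-3,6-bis[(tert-butyldimethylsilyl)oxy]-1,2-dimethylcyclohexane-1-carbaldehyde
Product: 8 (1S,2S,3R,4R)-2-(hydroxymethyl)-2,3-dimethylcyclohexane-1,4-diol, via bis-silyl primary alcohol 7 (not isolated)
Conditions: NaBH4, MeOH/THF, 0 °C; then HCl (1.25 M in MeOH), rt → 40 °C
Reagents that add atoms: none
Why: Borohydride reduction removes the formyl carbonyl first, so that no β-hydroxy aldehyde able to open ring A by retro-aldol cleavage is ever present, and acid-catalysed methanolysis of the two silyl ethers then gives the triol with all stereocentres untouched.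

Step 5
Reactants: 8 (1S,2S,3R,4R)-2-(hydroxymethyl)-2,3-dimethylcyclohexane-1,4-diol
Product: 9 (4aS,5R,6R,8aS)-2,2,4a,5-tetramethylhexahydro-4H-1,3-benzodioxin-6-ol
Conditions: Me2C(OMe)2, PPTS (cat.), acetone, rt
Reagents that add atoms: 2,2-dimethoxypropane, COC(C)(C)OC
Why: Thermodynamic acetalisation should select the six-membered 1,3-dioxane spanning the C10 and C6 hydroxyls (the alternatives are seven-membered or bridged), which leaves the C3 hydroxyl as the only free one.

Step 6
Reactants: 9 (4aS,5R,6R,8aS)-2,2,4a,5-tetramethylhexahydro-4H-1,3-benzodioxin-6-ol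
Product: 10 (4aS,5R,6R,8aS)-2,2,4a,5-tetramethylhexahydro-4H-1,3-benzodioxin-6-yl benzoate
Conditions: BzCl, pyridine, DMAP (cat.), CH2Cl2, 0 °C → rt
Reagents that add atoms: benzoyl chloride, O=C(Cl)c1ccccc1
Why: DMAP-catalysed acylation of the single secondary alcohol installs a benzoate that blocks C3–O from adding to C6 later and tolerates acid, oxidant, amine salts and low-temperature organocerium reagents.

Step 7
Reactants: 10 (4aS,5R,6R,8aS)-2,2,4a,5-tetramethylhexahydro-4H-1,3-benzodioxin-6-yl benzoate
Product: 11 (1R,2R,3S,4S)-4-hydroxy-3-(hydroxymethyl)-2,3-dimethylcyclohexyl benzoate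
Conditions: AcOH/H2O (4:1), 45 °C
Reagents that add atoms: none
Why: Acid hydrolysis of the isopropylidene acetal frees the 1,3-diol while the benzoate is inert and acyl migration is slow at low pH.

Step 8
Reactants: 11 (1R,2R,3S,4S)-4-hydroxy-3-(hydroxymethyl)-2,3-dimethylcyclohexyl benzoate
Product: 12 (1R,2R,3S)-3-formyl-2,3-dimethyl-4-oxocyclohexyl benzoate
Conditions: Dess–Martin periodinane (2.5 equiv), CH2Cl2, rt
Reagents that add atoms: none
Why: Dess–Martin oxidation converts the primary and the secondary alcohol into the C6 formyl and C10 keto groups under non-basic conditions, and the quaternary C5 between them cannot enolise, so its configuration is secure.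

Step 9
Reactants: 12 (1R,2R,3S)-3-formyl-2,3-dimethyl-4-oxocyclohexyl benzoate; 13 pentane-2,4-dione
Product: 16 (1R,2R,8aR)-7-acetyl-1,8a-dimethyl-6-oxo-1,2,3,4,6,8a-hexahydronaphthalen-2-yl benzoate, via alkylidene diketone 14 (not isolated), via β-hydroxy ketone 15 (not isolated)
Conditions: piperidine (0.2 equiv), AcOH (0.2 equiv), toluene, reflux, Dean–Stark
Reagents that add atoms: none
Why: Knoevenagel condensation of the diketone methylene with the formyl group (C6=C7), followed by intramolecular aldol condensation of an acetyl methyl group (C9) onto the C10 ketone, is the dienone annulation known for 2-formyl-2-alkylcyclohexanones; the symmetry of 13 removes any regiochemical question, and only the dehydrated cross-conjugated dienone is a thermodynamic sink.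

Step 10
Reactants: 16 (1R,2R,8aR)-7-acetyl-1,8a-dimethyl-6-oxo-1,2,3,4,6,8a-hexahydronaphthalen-2-yl benzoate
Product: 17 (1R,2R,8aR)-7-(2-hydroxypropan-2-yl)-1,8a-dimethyl-6-oxo-1,2,3,4,6,8a-hexahydronaphthalen-2-yl benzoate
Conditions: MeMgBr, CeCl3, THF, −78 °C; then H2O
Reagents that add atoms: methylmagnesium bromide, C[Mg]Br
Why: Organocerium 1,2-addition should select the exocyclic acetyl carbonyl, which is conjugated to one alkene only, over the doubly vinylogous ring carbonyl (C8) and the benzoate, while the hard, weakly basic reagent suppresses conjugate addition at C6.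

Step 11
Reactants: 17 (1R,2R,8aR)-7-(2-hydroxypropan-2-yl)-1,8a-dimethyl-6-oxo-1,2,3,4,6,8a-hexahydronaphthalen-2-yl benzoate
Product: 18 (4aR,5R,6R)-6-hydroxy-3-(2-hydroxypropan-2-yl)-4a,5-dimethyl-5,6,7,8-tetrahydronaphthalen-2(4aH)-one
Conditions: K2CO3, MeOH, rt
Reagents that add atoms: none
Why: Base-catalysed transesterification removes the benzoate as methyl benzoate; the tertiary alcohol sits on an sp2 carbon and so cannot undergo retro-aldol cleavage, and no stereocentre is acidic.

Step 12
Reactants: 19 prop-2-yn-1-ol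
Product: 21 (Z)-3-iodo-2-methylprop-2-en-1-ol, via vinylmagnesium alkoxide 20 (not isolated)
Conditions: MeMgBr (2.5 equiv), CuI (10 mol %), Et2O, −10 °C → rt; then I2, −10 °C; aqueous work-up
Reagents that add atoms: methylmagnesium bromide, C[Mg]Br; iodine, II
Why: Copper-catalysed anti-carbomagnesiation of the propargylic alkoxide places methyl on C2 and magnesium on C3 cis to the CH2O arm in a five-membered chelate, and iodinolysis with retention fixes the Z geometry.

Step 13
Reactants: 21 (Z)-3-iodo-2-methylprop-2-en-1-ol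
Product: 22 (Z)-3-iodo-2-methylprop-2-enoic acid
Conditions: CrO3, H2SO4, H2O, acetone, 0 °C
Reagents that add atoms: water, O (the new oxygen enters as the aldehyde hydrate; CrO3 is the oxidant)
Why: Jones oxidation takes the primary allylic alcohol through the aldehyde hydrate to the acid without affecting the vinyl iodide or its geometry.

Step 14
Reactants: 22 (Z)-3-iodo-2-methylprop-2-enoic acid
Product: 23 (Z)-2-methyl-3-(methylsulfanyl)prop-2-enoic acid
Conditions: NaSMe (2.2 equiv), CuI (10 mol %), DMF, 50 °C; then 1 M HCl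
Reagents that add atoms: sodium methanethiolate, C[S-].[Na+]
Why: Copper-catalysed vinylic C–S coupling of the Ullmann type, assisted by the cis carboxylate and backed by addition–elimination, should replace iodide by methylthiolate with retention, and the carboxylate form of the product resists the thiolate addition–elimination that would scramble the geometry.

Step 15
Reactants: 18 (4aR,5R,6R)-6-hydroxy-3-(2-hydroxypropan-2-yl)-4a,5-dimethyl-5,6,7,8-tetrahydronaphthalen-2(4aH)-one; 23 (Z)-2-methyl-3-(methylsulfanyl)prop-2-enoic acid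
Product: 24 (1R,2R,8aR)-7-(2-hydroxypropan-2-yl)-1,8a-dimethyl-6-oxo-1,2,3,4,6,8a-hexahydronaphthalen-2-yl (Z)-2-methyl-3-(methylsulfanyl)prop-2-enoate
Conditions: DCC, DMAP (0.1 equiv), CH2Cl2, 0 °C → rt
Reagents that add atoms: none
Why: Steglich esterification should acylate the secondary C3 hydroxyl while the tertiary C11 hydroxyl is inert; C3 keeps its configuration because only the O–H bond is broken, and low temperature with little DMAP should preserve the Z alkene.

Compound list
1 | (1E,3E)-buta-1,3-diene-1,4-diyl diacetate | CC(=O)O/C=C/C=C/OC(C)=O | starting material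
2 | dilithium (1E,3E)-buta-1,3-diene-1,4-bis(olate) | [Li]O/C=C/C=C/O[Li] | intermediate
3 | (1E,3E)-1,4-bis[(tert-butyldimethylsilyl)oxy]buta-1,3-diene | CC(C)(C)[Si](C)(C)O/C=C/C=C/O[Si](C)(C)C(C)(C)C | intermediate
4 | (E)-2-methylbut-2-enal | C/C=C(\C)C=O | starting material
5 | (1R,2S,5R,6R)-2,5-bis[(tert-butyldimethylsilyl)oxy]-1,6-dimethylcyclohex-3-ene-1-carbaldehyde (both silyloxy groups cis to the formyl group, methyls cis on the other face) | CC(C)(C)[Si](C)(C)O[C@@H]1C=C[C@H](O[Si](C)(C)C(C)(C)C)[C@](C)(C=O)[C@H]1C | intermediate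
6 | (1R,2R,3R,6S)-3,6-bis[(tert-butyldimethylsilyl)oxy]-1,2-dimethylcyclohexane-1-carbaldehyde | CC(C)(C)[Si](C)(C)O[C@@H]1CC[C@H](O[Si](C)(C)C(C)(C)C)[C@](C)(C=O)[C@H]1C | intermediate
7 | [(1S,2R,3R,6S)-3,6-bis[(tert-butyldimethylsilyl)oxy]-1,2-dimethylcyclohexyl]methanol | CC(C)(C)[Si](C)(C)O[C@@H]1CC[C@H](O[Si](C)(C)C(C)(C)C)[C@](C)(CO)[C@H]1C | intermediate
8 | (1S,2S,3R,4R)-2-(hydroxymethyl)-2,3-dimethylcyclohexane-1,4-diol | O[C@@H]1CC[C@H](O)[C@](C)(CO)[C@H]1C | intermediate
9 | (4aS,5R,6R,8aS)-2,2,4a,5-tetramethylhexahydro-4H-1,3-benzodioxin-6-ol | O[C@@H]1CC[C@@H]2OC(C)(C)OC[C@]2(C)[C@H]1C | intermediate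
10 | (4aS,5R,6R,8aS)-2,2,4a,5-tetramethylhexahydro-4H-1,3-benzodioxin-6-yl benzoate | O=C(c1ccccc1)O[C@@H]2CC[C@@H]3OC(C)(C)OC[C@]3(C)[C@H]2C | intermediate
11 | (1R,2R,3S,4S)-4-hydroxy-3-(hydroxymethyl)-2,3-dimethylcyclohexyl benzoate | O=C(c1ccccc1)O[C@@H]2CC[C@H](O)[C@](C)(CO)[C@H]2C | intermediate
12 | (1R,2R,3S)-3-formyl-2,3-dimethyl-4-oxocyclohexyl benzoate | O=C(c1ccccc1)O[C@@H]2CCC(=O)[C@](C)(C=O)[C@H]2C | intermediate
13 | pentane-2,4-dione | CC(=O)CC(C)=O | starting material
14 | (1R,2R,3R)-3-(2-acetyl-3-oxobut-1-en-1-yl)-2,3-dimethyl-4-oxocyclohexyl benzoate | O=C(c1ccccc1)O[C@@H]2CCC(=O)[C@](C)(C=C(C(C)=O)C(C)=O)[C@H]2C | intermediate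
15 | (1R,2R,8aR)-7-acetyl-4a-hydroxy-1,8a-dimethyl-6-oxo-1,2,3,4,4a,5,6,8a-octahydronaphthalen-2-yl benzoate (either configuration at C4a) | O=C(c1ccccc1)O[C@@H]2CCC3(O)CC(=O)C(C(C)=O)=C[C@]3(C)[C@H]2C | intermediate
16 | (1R,2R,8aR)-7-acetyl-1,8a-dimethyl-6-oxo-1,2,3,4,6,8a-hexahydronaphthalen-2-yl benzoate | O=C(c1ccccc1)O[C@@H]2CCC3=CC(=O)C(C(C)=O)=C[C@]3(C)[C@H]2C | intermediate
17 | (1R,2R,8aR)-7-(2-hydroxypropan-2-yl)-1,8a-dimethyl-6-oxo-1,2,3,4,6,8a-hexahydronaphthalen-2-yl benzoate | O=C(c1ccccc1)O[C@@H]2CCC3=CC(=O)C(C(C)(C)O)=C[C@]3(C)[C@H]2C | intermediate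
18 | (4aR,5R,6R)-6-hydroxy-3-(2-hydroxypropan-2-yl)-4a,5-dimethyl-5,6,7,8-tetrahydronaphthalen-2(4aH)-one | O[C@@H]1CCC2=CC(=O)C(C(C)(C)O)=C[C@]2(C)[C@H]1C | intermediate
19 | prop-2-yn-1-ol | C#CCO | starting material
20 | bromomagnesium (Z)-3-(bromomagnesio)-2-methylprop-2-en-1-olate | Br[Mg]/C=C(/C)CO[Mg]Br | intermediate
21 | (Z)-3-iodo-2-methylprop-2-en-1-ol | I/C=C(/C)CO | intermediate
22 | (Z)-3-iodo-2-methylprop-2-enoic acid | I/C=C(/C)C(=O)O | intermediate
23 | (Z)-2-methyl-3-(methylsulfanyl)prop-2-enoic acid | CS/C=C(/C)C(=O)O | intermediate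
24 | (1R,2R,8aR)-7-(2-hydroxypropan-2-yl)-1,8a-dimethyl-6-oxo-1,2,3,4,6,8a-hexahydronaphthalen-2-yl (Z)-2-methyl-3-(methylsulfanyl)prop-2-enoate | CS/C=C(/C)C(=O)O[C@@H]1CCC2=CC(=O)C(C(C)(C)O)=C[C@]2(C)[C@H]1C | target

Total steps: 15. Longest linear sequence: 12 steps (steps 1 to 11, then 15); the acid 23 takes 3 steps (12 to 14).

Steps most likely to fail

1. Step 2 (cycloaddition). The silyl dienol ether may attack the boron-bound formyl carbon or transfer silicon faster than the ring closes, and a silicon-mediated background reaction would erode facial control. The fallback sets out again from 1 and 4 and uses 1 itself as the diene. Its enol ester groups cannot transfer silicon and tolerate the more acidic AlBr3-activated form of the same oxazaborolidine at −20 °C → rt and high concentration. This should give (1R,4S,5R,6R)-5-formyl-5,6-dimethylcyclohex-2-ene-1,4-diyl diacetate F1. Hydrogenation over Rh/Al2O3 then gives (1S,2R,3R,4R)-2-formyl-2,3-dimethylcyclohexane-1,4-diyl diacetate F2, and LiAlH4 in THF reduces the formyl group and both esters, so the route is rejoined at triol 8.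

2. Step 9 (ring B annulation). The amine may deformylate the non-enolisable β-keto aldehyde (retro-Claisen loss of C6), or the reversible aldol may fail to close onto the hindered C10 ketone. The fallback sets out from 12 and replaces the reversible aldol by an irreversible phosphonate olefination. Diethyl (2,4-dioxopentyl)phosphonate F3 is made from the dianion of commercial diethyl (2-oxopropyl)phosphonate and N-methoxy-N-methylacetamide. It is condensed with 12 at its doubly activated methylene under amine-free Knoevenagel conditions (TiCl4, pyridine, THF, 0 °C) to give (1R,2R,3R)-3-[2-acetyl-4-(diethoxyphosphoryl)-3-oxobut-1-en-1-yl]-2,3-dimethyl-4-oxocyclohexyl benzoate F4. Intramolecular Horner–Wadsworth–Emmons reaction of F4 at C10 (LiCl, DBU, MeCN) closes ring B and comes back at 16.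

3. Step 10 (methyl addition). The reagent may fail to discriminate between the acetyl and the ring (C8) carbonyl, or may add conjugately at C6. The fallback sets out from 12 and runs the step-9 annulation with methyl acetoacetate to give methyl (7R,8R,8aR)-7-(benzoyloxy)-8,8a-dimethyl-3-oxo-3,5,6,7,8,8a-hexahydronaphthalene-2-carboxylate F5. Luche reduction (NaBH4, CeCl3, MeOH, −78 °C) masks C8 as methyl (7R,8R,8aR)-7-(benzoyloxy)-3-hydroxy-8,8a-dimethyl-3,5,6,7,8,8a-hexahydronaphthalene-2-carboxylate F6. Excess MeMgBr (THF, 0 °C) converts the ester into the tertiary carbinol and removes the benzoate, giving (4aR,5R,6R)-3-(2-hydroxypropan-2-yl)-4a,5-dimethyl-2,4a,5,6,7,8-hexahydronaphthalene-2,6-diol F7. MnO2 in CH2Cl2 oxidises only the doubly allylic C8 alcohol and comes back at 18.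

Further compounds
F1 | step 2 | (1R,4S,5R,6R)-5-formyl-5,6-dimethylcyclohex-2-ene-1,4-diyl diacetate | CC(=O)O[C@@H]1C=C[C@H](OC(C)=O)[C@](C)(C=O)[C@H]1C
F2 | step 2 | (1S,2R,3R,4R)-2-formyl-2,3-dimethylcyclohexane-1,4-diyl diacetate | CC(=O)O[C@@H]1CC[C@H](OC(C)=O)[C@](C)(C=O)[C@H]1C
F3 | step 9 | diethyl (2,4-dioxopentyl)phosphonate | CCOP(=O)(CC(=O)CC(C)=O)OCC
F4 | step 9 | (1R,2R,3R)-3-[2-acetyl-4-(diethoxyphosphoryl)-3-oxobut-1-en-1-yl]-2,3-dimethyl-4-oxocyclohexyl benzoate | O=C(c1ccccc1)O[C@@H]2CCC(=O)[C@](C)(C=C(C(C)=O)C(=O)CP(=O)(OCC)OCC)[C@H]2C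
F5 | step 10 | methyl (7R,8R,8aR)-7-(benzoyloxy)-8,8a-dimethyl-3-oxo-3,5,6,7,8,8a-hexahydronaphthalene-2-carboxylate | O=C(c1ccccc1)O[C@@H]2CCC3=CC(=O)C(C(=O)OC)=C[C@]3(C)[C@H]2C
F6 | step 10 | methyl (7R,8R,8aR)-7-(benzoyloxy)-3-hydroxy-8,8a-dimethyl-3,5,6,7,8,8a-hexahydronaphthalene-2-carboxylate | O=C(c1ccccc1)O[C@@H]2CCC3=CC(O)C(C(=O)OC)=C[C@]3(C)[C@H]2C
F7 | step 10 | (4aR,5R,6R)-3-(2-hydroxypropan-2-yl)-4a,5-dimethyl-2,4a,5,6,7,8-hexahydronaphthalene-2,6-diol | O[C@@H]1CCC2=CC(O)C(C(C)(C)O)=C[C@]2(C)[C@H]1C
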